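## Retrosynthetic overview
1. 14 ⇐ methyl ester 13 ⇐ closure of the pyran ring at the aryl C8a–O1 bond. A visible-light, phenoxyl-radical-enabled SNAr lets the tertiary carbinol oxygen of 12 displace an aryl fluoride.
2. 12 ⇐ 11 by E→Z energy transfer. 11 ⇐ Heck C4–C4a bond between vinyl carbinol 8 and bromofluorophenol 10, which comes from 3-bromo-2-fluorotoluene by C–H borylation/oxidation.
3. 8 ⇐ C7′=C8′ (Z) by Still–Gennari olefination of aldehyde 4 with the α-homoprenyl phosphonate 7.
4. 4 ⇐ C5′–C6′ bond and E-C3′=C4′ by Claisen rearrangement ⇐ Schenck ene product 2 ⇐ (S)-linalool 1. Linalool supplies C2 with its C–O bond, which is never broken.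
5. Ring order: the benzene ring is bought. The pyran is the only ring made, in step 8 of 9.

Assumption: (S)-(+)-linalool (coriandrol, the coriander-oil enantiomer) is bought at the highest ee on offer. The route neither raises nor lowers the ee, so the ee of 14 equals that of the lot.
Locants: chromene numbering is used for the bicycle. The side chain runs C1′ (on C2) to C12′, with CO2H on C8′. A one-pot operation counts as one step.

## Route

**Step 1**
Reactants: 1, (S)-(+)-linalool
Product: 2, (3S,6RS)-3,7-dimethylocta-1,7-diene-3,6-diol
Conditions: O2, TPP (0.2 mol%), CH2Cl2, white LED, 0 °C; then PPh3, 0 °C→rt; SiO2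
Reagents that add atoms: dioxygen, O=O (one O retained)
Why: In this Schenck ene reaction 1O2 attacks only the trisubstituted alkene (the vinyl carbinol is inert) and gives about 1:1 secondary and tertiary allylic hydroperoxides that PPh3 reduces, the secondary alcohol 2 being separated by chromatography; the new C6 centre forms unselectively but is erased in step 2, and C3 (S) is untouched.

**Step 2**
Reactants: 2; 3, ethyl vinyl ether
Product: 4, (4E,8S)-8-hydroxy-4,8-dimethyldeca-4,9-dienal
Conditions: 3 (solvent), Hg(OAc)2 (10 mol%), NaOAc, reflux; K2CO3 quench, concentrate; PhMe, 1% Et3N, 120 °C, sealed tube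
Reagents that add atoms: ethyl vinyl ether (3), C=COCC (its CH=CH2 unit becomes C7′/C6′)
Why: Hg(II) transvinylation takes the secondary OH much faster than the tertiary one, and the aliphatic Claisen [3,3] rearrangement through a chair with the chain equatorial forms C5′–C6′ and the E-C3′=C4′ alkene (about 9:1 E:Z expected, both C6 epimers converge, minor Z removed on AgNO3–silica) under non-acidic conditions that cannot ionise the tertiary allylic alcohol.

**Step 3**
Reactants: 5, methyl bis(2,2,2-trifluoroethyl)phosphonoacetate; 6, 5-bromo-2-methylpent-2-ene
Product: 7, methyl 2-[bis(2,2,2-trifluoroethoxy)phosphoryl]-6-methylhept-5-enoate (racemic)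
Conditions: NaH, NaI (cat.), DMF, 0→45 °C
Reagents that add atoms: none (both partners are listed reactants)
Why: This is an SN2 alkylation of the stabilised phosphonoacetate carbanion by a primary homoallylic halide (in situ Finkelstein), and the racemic α-centre disappears in step 4.

**Step 4**
Reactants: 4; 7
Product: 8, methyl (2Z,6E,10S)-10-hydroxy-6,10-dimethyl-2-(4-methylpent-3-en-1-yl)dodeca-2,6,11-trienoate
Conditions: 7, KHMDS, 18-crown-6, THF, −78 °C; then 4, −78 °C
Reagents that add atoms: none
Why: In the Still–Gennari olefination the electron-poor trifluoroethyl phosphonate eliminates irreversibly from the kinetic adduct and places the ester cis to the aldehyde-derived chain (2Z, ≥10:1 expected), while the preformed potassium phosphonate is too weak a base to touch the tertiary OH.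

**Step 5**
Reactants: 9, 3-bromo-2-fluorotoluene
Product: 10, 3-bromo-4-fluoro-5-methylphenol
Conditions: [Ir(OMe)(cod)]2 (1 mol%), dtbpy (2 mol%), B2pin2, THF, 70 °C; then Oxone, acetone/H2O, rt (one pot)
Reagents that add atoms: Oxone (KHSO5), [K+].[O-]S(=O)(=O)OO (supplies the phenol O)
Why: Sterically governed Ir-catalysed C–H borylation of a 1,2,3-trisubstituted arene hits only the C–H with no ortho neighbour (para to F), and the boronate is oxidised in the same pot with C–Br and C–F intact.

**Step 6**
Reactants: 8; 10
Product: 11, methyl (2Z,6E,10S,11E)-12-(2-fluoro-5-hydroxy-3-methylphenyl)-10-hydroxy-6,10-dimethyl-2-(4-methylpent-3-en-1-yl)dodeca-2,6,11-trienoate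
Conditions: Pd(OAc)2 (5 mol%), P(o-tol)3 (12 mol%), Et3N, MeCN, 85 °C
Reagents that add atoms: none
Why: In this Mizoroki–Heck reaction ArPd adds to the terminal carbon of the only monosubstituted alkene, and because the carbinol carbon carries no H, syn β-H elimination can only give the E-styrene; the trisubstituted alkenes, enoate, C–F and free OH groups are spectators and C10 is untouched.

**Step 7**
Reactants: 11
Product: 12, the (11Z)-isomer of 11
Conditions: fac-Ir(ppy)3 (0.5 mol%), MeCN (0.02 M), 450 nm LED, Ar, rt, stopped at the photostationary state (about 1 h); Et3N-washed SiO2, E isomer recycled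
Reagents that add atoms: none
Why: In this contra-thermodynamic E→Z isomerisation by triplet energy transfer the sensitiser (ET about 55–58 kcal/mol) excites the planar E-styrene but not the Z isomer, which A1,3 strain against the quaternary carbinol twists out of conjugation, so Z accumulates (≥9:1 expected), while the isolated alkenes and the enoate (ET >70) are not sensitised.

**Step 8 (key step)**
Reactants: 12
Product: 13, methyl (2Z,6E)-9-[(2S)-6-hydroxy-2,8-dimethyl-2H-chromen-2-yl]-6-methyl-2-(4-methylpent-3-en-1-yl)nona-2,6-dienoate
Conditions: [Ru(bpy)3](PF6)2 (1 mol%), Cs2CO3 (2.5 equiv), 4 Å MS, MeCN (0.02 M), 455 nm LED, Ar, 25 °C, amber work-up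
Reagents that add atoms: none (HF is lost)
Why: Proposed new method: visible-light phenoxyl-radical-enabled intramolecular SNAr etherification, in which excited Ru(II) (about +0.8 V; ET about 47 kcal/mol, too low to sensitise the styrene, the chromene or a chromene/C3′=C4′ [2+2]) oxidises the caesium phenoxide of 12 to its phenoxyl radical, whose O• is a far stronger para-acceptor than a nitro group, so the para C–F carbon is attacked by the tertiary carbinol O held over it by the Z-alkene (six-membered transition state, carbonate as general base), fluoride leaves, and Ru(I) returns the electron to the product 4-alkoxyphenoxyl radical (a photoredox loop is needed because this more stabilised radical could not propagate a chain); only the aryl C–F bond breaks and the carbinol C–O bond is never touched, so C2 keeps the linalool configuration (S); the closest known reaction types are radical-activated SNAr of 4-halophenols with carboxylates under a catalytic chemical oxidant and cation-radical-accelerated SNAr of fluoroarenes with azoles or amines, whereas an alcohol nucleophile, photochemical phenoxyl generation for SNAr and 2H-chromene ring closure are not known.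

**Step 9**
Reactants: 13
Product: 14, (S)-sargachromenol
Conditions: LiOH, THF/MeOH/H2O, Ar, dark, 40 °C; citric acid to pH 4
Reagents that add atoms: hydroxide/water, [Li+].[OH-] (acyl–O cleavage)
Why: This is a BAc2 saponification of the hindered methyl ester, where argon protects the phenoxide from autoxidation and 40 °C in the dark stays well below the conditions for electrocyclic chromene opening (racemisation) or Z→E enoate isomerisation.

## Compound list
| No. | Name | SMILES | Role |
|---|---|---|---|
| 1 | (S)-(+)-linalool | CC(C)=CCC[C@](C)(O)C=C | starting material |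
| 2 | (3S,6RS)-3,7-dimethylocta-1,7-diene-3,6-diol | C=C(C)C(O)CC[C@](C)(O)C=C | intermediate |
| 3 | ethyl vinyl ether | C=COCC | starting material |
| 4 | (4E,8S)-8-hydroxy-4,8-dimethyldeca-4,9-dienal | O=CCC/C(C)=C/CC[C@](C)(O)C=C | intermediate |
| 5 | methyl bis(2,2,2-trifluoroethyl)phosphonoacetate | COC(=O)CP(=O)(OCC(F)(F)F)OCC(F)(F)F | starting material |
| 6 | 5-bromo-2-methylpent-2-ene | CC(C)=CCCBr | starting material |
| 7 | methyl 2-[bis(2,2,2-trifluoroethoxy)phosphoryl]-6-methylhept-5-enoate | COC(=O)C(CCC=C(C)C)P(=O)(OCC(F)(F)F)OCC(F)(F)F | intermediate |
| 8 | (2Z,6E,10S)-trienoate carbinol | CC(C)=CCC/C(=C/CC/C(C)=C/CC[C@](C)(O)C=C)C(=O)OC | intermediate |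
| 9 | 3-bromo-2-fluorotoluene | Cc1cccc(Br)c1F | starting material |
| 10 | 3-bromo-4-fluoro-5-methylphenol | Cc1cc(O)cc(Br)c1F | intermediate |
| 11 | (11E)-fluorostyrenyl carbinol | CC(C)=CCC/C(=C/CC/C(C)=C/CC[C@](C)(O)/C=C/c1cc(O)cc(C)c1F)C(=O)OC | intermediate |
| 12 | (11Z)-fluorostyrenyl carbinol | CC(C)=CCC/C(=C/CC/C(C)=C/CC[C@](C)(O)/C=C\c1cc(O)cc(C)c1F)C(=O)OC | intermediate |
| 13 | methyl (S)-sargachromenoate | CC(C)=CCC/C(=C/CC/C(C)=C/CC[C@@]1(C)C=Cc2cc(O)cc(C)c2O1)C(=O)OC | intermediate |
| 14 | (S)-sargachromenol | CC(C)=CCC/C(=C/CC/C(C)=C/CC[C@@]1(C)C=Cc2cc(O)cc(C)c2O1)C(=O)O | target |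

## Totals and risks
Total steps: 9. Longest linear sequence: 7 (steps 1, 2, 4, 6, 7, 8, 9 from (S)-linalool). No protecting groups are used.

Steps most likely to fail:

1. **Step 8 (new reaction).**
   - Risks: phenoxyl dimerisation at the free C5/C7 positions, SNAr too slow with a neutral tertiary OH, and ee erosion if the product chromenoxyl radical opens reversibly at C2–O. Check the ee by chiral HPLC against conversion.
   - Fallback (known chemistry): use the bromo analogue. 2-Bromo-3-iodotoluene goes through the same borylation/oxidation and is then TBS-protected. Heck coupling is run at C–I, followed by the same E→Z step.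
   - The ring is then closed by Pd-catalysed intramolecular C–O coupling of the tertiary alcohol with the aryl bromide (bulky biaryl phosphine, Cs2CO3, toluene, ≤80 °C). The aryl TBS ether falls off in the final LiOH step, and the carbinol C–O bond is again untouched.

2. **Step 7.**
   - Risks: the styrene triplet can undergo intramolecular [2+2] with the C6=C7 alkene (a 1,6-diene), or the Z:E ratio may be poor.
   - Fallback: avoid alkene geometry altogether. 9-BBN hydroboration of the vinyl group of 8 and B-alkyl Suzuki coupling with 10 give the saturated tether.
   - Closing the C–O bond then gives the chromanol. C3=C4 is installed last by DDQ dehydrogenation of the 6-O-acetate, a known chroman-to-chromene conversion.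

3. **Step 2.**
   - Risks: vinyl transfer to the tertiary OH, cyclic acetal formation from the 1,4-diol, and only about 9:1 E:Z.
   - Fallback: drop the ene/sigmatropic sequence. SeO2/t-BuOOH allylic oxidation of 1 gives the (E)-8-alcohol, with the geometry fixed by the ene/[2,3] mechanism.
   - The alcohol is converted to the primary allylic bromide (CBr4/PPh3). This alkylates lithiated acetaldehyde tert-butylimine, and mild acid hydrolysis gives 4. The sequence replaces steps 1–2 and is one step longer.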